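**Plan**

- The six O–H bonds are traced back to benzyl ethers. All six aryl C–O bonds are then cut to C–F bonds: the oxygens at C2, C4 and C6 of the butanoyl ring (ring A) and at C2', C4' and C6' of the propanoyl ring (ring B) each sit ortho or para to that ring's C1 acyl carbonyl, so each can arise from an acyl-activated fluoride.
- The hexafluoro diketone is cut next at the ring A–butanoyl bond (Friedel–Crafts acylation) and then at the CH2–ring A bond (benzyl–aryl cross-coupling). This leaves a bromomethyl propanoyl arene for ring B.
- Forward: 1,3,5-trifluorobenzene is methylated once (ring A) or twice (ring B). Ring B is acylated and brominated at one methyl, then joined to magnesiated and zincated ring A. Ring A is acylated, the six fluorides are exchanged for benzyloxy groups, and hydrogenolysis ends the route.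
- No ring is formed; both benzene rings come from 1,3,5-trifluorobenzene.
- The target has no stereocentre and no double-bond geometry, so there is nothing to control.

Key step: step 7

Remark: the target is treated as its hexahydroxy diketone tautomer. 1,3,5-Trifluorobenzene, iodomethane, propanoyl chloride, butanoyl chloride, N-bromosuccinimide, benzyl alcohol and a THF solution of TMPMgCl·LiCl, the lithium chloride complex of (2,2,6,6-tetramethylpiperidin-1-yl)magnesium chloride, are taken as commercial.

**Route**

Step 1
Reactants: 1 1,3,5-trifluorobenzene; 2 iodomethane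
Product: 4 2,4,6-trifluorotoluene, via (2,4,6-trifluorophenyl)lithium 3 (not isolated)
Conditions: n-BuLi (1.0 equiv), THF, −78 °C; then MeI, −78 °C → rt
Reagents that add atoms: iodomethane, CI
Why: Fluorine-directed ortho-lithiation followed by SN2 methylation; every C–H of 1 lies between two fluorines and is deprotonated cleanly at −78 °C, where the aryllithium does not lose LiF to an aryne.

Step 2
Reactants: 4 2,4,6-trifluorotoluene; 2 iodomethane
Product: 6 1,3,5-trifluoro-2,4-dimethylbenzene, via (2,4,6-trifluoro-3-methylphenyl)lithium 5 (not isolated)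
Conditions: n-BuLi (1.0 equiv), THF, −78 °C; then MeI, −78 °C → rt
Reagents that add atoms: iodomethane, CI
Why: The same directed ortho-lithiation and alkylation; the two free ring positions of 4 are equivalent and each is flanked by two fluorines, so ring metalation should outpace benzylic deprotonation and only one dimethyl isomer can form.

Step 3
Reactants: 6 1,3,5-trifluoro-2,4-dimethylbenzene; 7 propanoyl chloride
Product: 8 1-(2,4,6-trifluoro-3,5-dimethylphenyl)propan-1-one
Conditions: EtCOCl (1.2 equiv), AlCl3 (1.5 equiv), CH2Cl2, 0 °C → reflux; aqueous HCl work-up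
Reagents that add atoms: propanoyl chloride, CCC(=O)Cl
Why: Friedel–Crafts acylation; the only ring C–H of 6 is ortho, ortho and para to three fluorines, whose lone pairs stabilise the Wheland cation as in the AlCl3 acylation of 1,3,5-trifluorobenzene, and the ketone formed is deactivated against further attack.

Step 4
Reactants: 8 1-(2,4,6-trifluoro-3,5-dimethylphenyl)propan-1-one; 9 N-bromosuccinimide
Product: 10 1-[3-(bromomethyl)-2,4,6-trifluoro-5-methylphenyl]propan-1-one
Conditions: NBS (0.9 equiv), AIBN (cat.), PhCF3, 80 °C; unreacted 8 recovered and recycled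
Reagents that add atoms: N-bromosuccinimide, O=C1CCC(=O)N1Br
Why: Wohl–Ziegler benzylic bromination; the bromine atom should abstract hydrogen from the two equivalent aryl methyl groups in preference to the polarity-mismatched α-keto C–H, and substoichiometric NBS at partial conversion limits double bromination.

Step 5
Reactants: 4 2,4,6-trifluorotoluene; 10 1-[3-(bromomethyl)-2,4,6-trifluoro-5-methylphenyl]propan-1-one
Product: 13 1-[2,4,6-trifluoro-3-methyl-5-[(2,4,6-trifluoro-3-methylphenyl)methyl]phenyl]propan-1-one, via (2,4,6-trifluoro-3-methylphenyl)magnesium chloride 11 (not isolated), via (2,4,6-trifluoro-3-methylphenyl)zinc chloride 12 (not isolated)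
Conditions: 4 (1.4 equiv), TMPMgCl·LiCl (1.3 equiv), THF, 0 → 25 °C; ZnCl2 (1.4 equiv), 0 °C; then 10, Pd(PPh3)4 (5 mol%), THF, 25 → 50 °C
Reagents that add atoms: none
Why: Deprotonative magnesiation followed by Negishi cross-coupling; the hindered magnesium amide removes the ring C–H of 4 that lies between two fluorines, as it does in other polyhaloarenes, the arylmagnesium chloride does not lose fluoride to an aryne at 25 °C, and after exchange to zinc the arylzinc chloride neither adds to nor enolises the ketone of 10 while the benzylic C–Br bond adds oxidatively to zerovalent palladium and transmetalation with reductive elimination should form the aryl–CH2 bond.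

Step 6
Reactants: 13 1-[2,4,6-trifluoro-3-methyl-5-[(2,4,6-trifluoro-3-methylphenyl)methyl]phenyl]propan-1-one; 14 butanoyl chloride
Product: 15 1-[2,4,6-trifluoro-3-methyl-5-[(2,4,6-trifluoro-3-methyl-5-propanoylphenyl)methyl]phenyl]butan-1-one
Conditions: n-PrCOCl (1.5 equiv), AlCl3 (3 equiv), 1,2-dichloroethane, 0 → 50 °C; aqueous HCl work-up
Reagents that add atoms: butanoyl chloride, CCCC(=O)Cl
Why: Friedel–Crafts acylation; the propanoyl ring is fully substituted and deactivated as its AlCl3 complex, so the acylium ion can enter only the single free C–H of the other ring, which is ortho, ortho and para to fluorine as in step 3.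

Step 7
Reactants: 15 1-[2,4,6-trifluoro-3-methyl-5-[(2,4,6-trifluoro-3-methyl-5-propanoylphenyl)methyl]phenyl]butan-1-one; 16 benzyl alcohol
Product: 18 1-[2,4,6-tris(benzyloxy)-3-methyl-5-[[2,4,6-tris(benzyloxy)-3-methyl-5-propanoylphenyl]methyl]phenyl]butan-1-one, via sodium benzyloxide 17 (not isolated)
Conditions: BnOH (12 equiv), NaH (9 equiv), THF, 0 °C → rt; then 15, DMSO, argon, 25 → 80 °C
Reagents that add atoms: benzyl alcohol, OCc1ccccc1
Why: Each C–O bond forms by addition–elimination (nucleophilic aromatic substitution): benzyloxide adds to a fluorine-bearing carbon, the Meisenheimer anion is stabilised by the ortho or para acyl carbonyl and by the inductive pull of the fluorines still present, and fluoride leaves; this happens three times on each ring. The closest known reaction type is the alkoxide displacement of ortho and para fluorides in fluorinated aryl ketones, benzonitriles and nitroarenes. No ring closes and no stereocentre forms. The step needs complete sixfold substitution without attack at the ketones: no fluorine is meta to its acyl group, so none is left unactivated, and both carbonyls are flanked by two ortho substituents, which shields them from alkoxide addition and C–C cleavage. Free benzyl alcohol in excess keeps the propanoyl and butanoyl groups largely un-enolised, so the activating groups stay switched on. The last displacement on each ring is the slowest, since two benzyloxy groups already enrich the ring, which is why excess alkoxide, DMSO and 80 °C are specified.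

Step 8
Reactants: 18 1-[2,4,6-tris(benzyloxy)-3-methyl-5-[[2,4,6-tris(benzyloxy)-3-methyl-5-propanoylphenyl]methyl]phenyl]butan-1-one
Product: 19 1-[2,4,6-trihydroxy-3-methyl-5-[(2,4,6-trihydroxy-3-methyl-5-propanoylphenyl)methyl]phenyl]butan-1-one
Conditions: H2 (1 atm), Pd/C (10%), EtOAc/MeOH, rt
Reagents that add atoms: none
Why: Catalytic hydrogenolysis of aryl benzyl ethers; the neutral conditions should leave the hydrogen-bonded aryl ketones and the methylene bridge between the two phloroglucinol rings untouched.

**Compound list**

1 | 1,3,5-trifluorobenzene | Fc1cc(F)cc(F)c1 | starting material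
2 | iodomethane | CI | starting material
3 | (2,4,6-trifluorophenyl)lithium | [Li]c1c(F)cc(F)cc1F | intermediate
4 | 2,4,6-trifluorotoluene | Cc1c(F)cc(F)cc1F | intermediate
5 | (2,4,6-trifluoro-3-methylphenyl)lithium | [Li]c1c(F)cc(F)c(C)c1F | intermediate
6 | 1,3,5-trifluoro-2,4-dimethylbenzene | Cc1c(F)cc(F)c(C)c1F | intermediate
7 | propanoyl chloride | CCC(=O)Cl | starting material
8 | 1-(2,4,6-trifluoro-3,5-dimethylphenyl)propan-1-one | CCC(=O)c1c(F)c(C)c(F)c(C)c1F | intermediate
9 | N-bromosuccinimide | O=C1CCC(=O)N1Br | starting material
10 | 1-[3-(bromomethyl)-2,4,6-trifluoro-5-methylphenyl]propan-1-one | CCC(=O)c1c(F)c(C)c(F)c(CBr)c1F | intermediate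
11 | (2,4,6-trifluoro-3-methylphenyl)magnesium chloride | Cl[Mg]c1c(F)cc(F)c(C)c1F | intermediate
12 | (2,4,6-trifluoro-3-methylphenyl)zinc chloride | Cl[Zn]c1c(F)cc(F)c(C)c1F | intermediate
13 | 1-[2,4,6-trifluoro-3-methyl-5-[(2,4,6-trifluoro-3-methylphenyl)methyl]phenyl]propan-1-one | CCC(=O)c1c(F)c(C)c(F)c(Cc2c(F)cc(F)c(C)c2F)c1F | intermediate
14 | butanoyl chloride | CCCC(=O)Cl | starting material
15 | 1-[2,4,6-trifluoro-3-methyl-5-[(2,4,6-trifluoro-3-methyl-5-propanoylphenyl)methyl]phenyl]butan-1-one | CCCC(=O)c1c(F)c(C)c(F)c(Cc2c(F)c(C)c(F)c(C(=O)CC)c2F)c1F | intermediate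
16 | benzyl alcohol | OCc1ccccc1 | starting material
17 | sodium benzyloxide | [Na+].[O-]Cc1ccccc1 | intermediate
18 | 1-[2,4,6-tris(benzyloxy)-3-methyl-5-[[2,4,6-tris(benzyloxy)-3-methyl-5-propanoylphenyl]methyl]phenyl]butan-1-one | CCCC(=O)c1c(OCc2ccccc2)c(C)c(OCc2ccccc2)c(Cc2c(OCc3ccccc3)c(C)c(OCc3ccccc3)c(C(=O)CC)c2OCc2ccccc2)c1OCc1ccccc1 | intermediate
19 | 1-[2,4,6-trihydroxy-3-methyl-5-[(2,4,6-trihydroxy-3-methyl-5-propanoylphenyl)methyl]phenyl]butan-1-one | CCCC(=O)c1c(O)c(C)c(O)c(Cc2c(O)c(C)c(O)c(C(=O)CC)c2O)c1O | target

**Step count**

Total steps: 8. Longest linear sequence: 8 steps (1 → 4 → 6 → 8 → 10 → 13 → 15 → 18 → 19); compound 4 from step 1 also serves as the second coupling partner in step 5.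

**Steps most likely to fail**

Step 7. The substitution may stall before the sixth displacement: each ring grows electron-rich, and two ortho benzyloxy groups twist the ketone out of conjugation. Enolate formation may switch off the activating group, alkoxide may add to a carbonyl and cleave the aryl–acyl bond, or alkoxide may dealkylate an ortho benzyl ether to a phenoxide that stops further substitution. Fallback: setting out from 15, the fluorides would be displaced with sodium methoxide in methanol/DMSO at 60–80 °C. Methoxide is a smaller nucleophile, and in its own protic solvent the ketones stay un-enolised. This should give the hexamethyl ether 1-[2,4,6-trimethoxy-3-methyl-5-[(2,4,6-trimethoxy-3-methyl-5-propanoylphenyl)methyl]phenyl]butan-1-one F1. Exhaustive O-demethylation with BBr3 in CH2Cl2 (−78 °C → rt) would then come back to the route at the target 19, without passing through 18.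

Step 4. Bromination may run on to the bis(bromomethyl) and dibromomethyl compounds, and ionic α-bromination of the ketone through its enol may compete with the radical chain. Fallback: setting out from 4, lithiation as in step 2 (aryllithium 5) and a DMF quench would give 2,4,6-trifluoro-3-methylbenzaldehyde F2. NaBH4 reduction would give (2,4,6-trifluoro-3-methylphenyl)methanol F3, and TBSCl with imidazole would give tert-butyldimethyl[(2,4,6-trifluoro-3-methylphenyl)methoxy]silane F4. Lithiation of the last ring C–H (LDA, THF, −78 °C) would form [3-[[tert-butyl(dimethyl)silyl]oxymethyl]-2,4,6-trifluoro-5-methylphenyl]lithium F5. Acylation with N-methoxy-N-methylpropanamide would give 1-[3-[[tert-butyl(dimethyl)silyl]oxymethyl]-2,4,6-trifluoro-5-methylphenyl]propan-1-one F6. Ph3PBr2 in CH2Cl2 would convert the silyl ether directly into the bromide, returning to the route at 10 with the benzylic carbon placed unambiguously.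

Step 6. Under AlCl3 and HCl the diarylmethane may undergo ipso protonation or ipso acylation with loss or migration of the benzyl group, and fluoride–chloride exchange is possible on prolonged heating. Fallback: the butanoyl group would be installed before the rings are joined. Setting out from 4, Friedel–Crafts acylation with butanoyl chloride and AlCl3 would give 1-(2,4,6-trifluoro-3-methylphenyl)butan-1-one F7. Iodination of the remaining ring position (N-iodosuccinimide, TfOH) would give 1-(2,4,6-trifluoro-3-iodo-5-methylphenyl)butan-1-one F8. Zinc insertion (Zn dust, LiCl, THF) would form the ketone-tolerant (3-butanoyl-2,4,6-trifluoro-5-methylphenyl)zinc iodide F9. Negishi coupling of F9 with 10 under Pd(PPh3)4 would come back to the route at 15.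

**Further compounds**

F1 | step 7 | 1-[2,4,6-trimethoxy-3-methyl-5-[(2,4,6-trimethoxy-3-methyl-5-propanoylphenyl)methyl]phenyl]butan-1-one | CCCC(=O)c1c(OC)c(C)c(OC)c(Cc2c(OC)c(C)c(OC)c(C(=O)CC)c2OC)c1OC
F2 | step 4 | 2,4,6-trifluoro-3-methylbenzaldehyde | Cc1c(F)cc(F)c(C=O)c1F
F3 | step 4 | (2,4,6-trifluoro-3-methylphenyl)methanol | Cc1c(F)cc(F)c(CO)c1F
F4 | step 4 | tert-butyldimethyl[(2,4,6-trifluoro-3-methylphenyl)methoxy]silane | Cc1c(F)cc(F)c(CO[Si](C)(C)C(C)(C)C)c1F
F5 | step 4 | [3-[[tert-butyl(dimethyl)silyl]oxymethyl]-2,4,6-trifluoro-5-methylphenyl]lithium | [Li]c1c(F)c(C)c(F)c(CO[Si](C)(C)C(C)(C)C)c1F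
F6 | step 4 | 1-[3-[[tert-butyl(dimethyl)silyl]oxymethyl]-2,4,6-trifluoro-5-methylphenyl]propan-1-one | CCC(=O)c1c(F)c(C)c(F)c(CO[Si](C)(C)C(C)(C)C)c1F
F7 | step 6 | 1-(2,4,6-trifluoro-3-methylphenyl)butan-1-one | CCCC(=O)c1c(F)cc(F)c(C)c1F
F8 | step 6 | 1-(2,4,6-trifluoro-3-iodo-5-methylphenyl)butan-1-one | CCCC(=O)c1c(F)c(I)c(F)c(C)c1F
F9 | step 6 | (3-butanoyl-2,4,6-trifluoro-5-methylphenyl)zinc iodide | CCCC(=O)c1c(F)c([Zn]I)c(F)c(C)c1F
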